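**Retrosynthetic overview**
1. No ring is made. Both benzene rings are bought with all six bromines in place, and the one strategic bond is the diaryl ether C–O bond.
2. Ring B: 2,4-dibromo-1-iodobenzene 1 is oxidised at iodine and capped with the throw-away arene 1,3,5-trimethoxybenzene 2 (through iodane 3) to give iodonium tosylate 4. This is a 2,4-dibromophenyl cation equivalent, an arene carbon with reversed polarity.
3. Ring A: tetrabromocatechol 5 is used without protection as its mono-potassium salt 6.
4. Key disconnection: the ArO–Ar bond, formed by ligand coupling inside aryloxy-iodane 7 to give target 8 directly.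
5. Order: iodonium salt first, ether bond last. There is no protecting group and no late bromination.

Assumption: the target has no stereocentre and its diaryl ether axis rotates freely at room temperature, so it is achiral and "single enantiomer" means the compound as drawn.

**Step 1**
Reactants: 1 2,4-dibromo-1-iodobenzene; 2 1,3,5-trimethoxybenzene
Product: 4 (2,4-dibromophenyl)(2,4,6-trimethoxyphenyl)iodonium p-toluenesulfonate, via Koser-type hydroxy(tosyloxy)iodane 3 (not isolated)
Conditions: mCPBA (1.05 equiv), TsOH·H2O (1.05 equiv), MeCN, 77 °C, 30 min; then 2 (1.05 equiv), 77 °C, 10 min; Et2O trituration, filter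
Reagents that add atoms: p-toluenesulfonic acid monohydrate, Cc1ccc(cc1)S(=O)(=O)O.O (tosylate of 3 and 4); mCPBA, OOC(=O)c1cccc(Cl)c1 (the hydroxyl oxygen of 3 only, lost as water on going to 4)
Why: mCPBA with TsOH oxidises the aryl iodide to the trivalent-iodine sulfonate 3, and the very electron-rich arene 2 then attacks iodine by electrophilic aromatic substitution (one-pot synthesis of aryl(trimethoxyphenyl)iodonium salts), the salt crystallising from ether; no stereocentre is formed.

**Step 2**
Reactants: 5 3,4,5,6-tetrabromobenzene-1,2-diol (tetrabromocatechol); 4 (2,4-dibromophenyl)(2,4,6-trimethoxyphenyl)iodonium p-toluenesulfonate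
Product: 8 3,4,5,6-tetrabromo-2-(2,4-dibromophenoxy)phenol (the target), via potassium monophenoxide 6 (not isolated), via aryloxy-λ3-iodane 7 (not isolated)
Conditions: 5 (1.5 equiv), KOtBu (1.5 equiv), THF, 0 °C, 15 min; then 4 (1.0 equiv), THF/MeCN 1:1, 60 °C, 16 h; 1 M HCl; phenols extracted into 1 M NaOH, re-acidified, SiO2
Reagents that add atoms: KOtBu, CC(C)(C)[O-].[K+] (the potassium of intermediate 6 only; no atom of it remains in 7 or 8)
Why: the hydrogen-bonded monophenoxide 6 displaces tosylate on iodine to give T-shaped iodane 7, which collapses by ligand coupling at the ipso carbon of the electron-poor, ortho-substituted 2,4-dibromophenyl group while the electron-rich trimethoxyphenyl stays on iodine (metal-free O-arylation of a phenol by a diaryliodonium salt, the aryl iodane acting as an aryl cation equivalent); mono-arylation is favoured because only one oxygen is ionised, the iodonium salt is limiting and product 8 is expected to be a slightly weaker, more hindered acid than 5; no stereocentre is formed.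

**Compound list**
1 | 2,4-dibromo-1-iodobenzene | Ic1ccc(Br)cc1Br | starting material
2 | 1,3,5-trimethoxybenzene | COc1cc(OC)cc(OC)c1 | starting material
3 | 2,4-dibromo-1-[hydroxy(tosyloxy)-λ3-iodanyl]benzene | Cc1ccc(cc1)S(=O)(=O)OI(O)c1ccc(Br)cc1Br | intermediate
4 | (2,4-dibromophenyl)(2,4,6-trimethoxyphenyl)iodonium p-toluenesulfonate | COc1cc(OC)c([I+]c2ccc(Br)cc2Br)c(OC)c1.Cc1ccc(cc1)S(=O)(=O)[O-] | intermediate
5 | 3,4,5,6-tetrabromobenzene-1,2-diol (tetrabromocatechol) | Oc1c(O)c(Br)c(Br)c(Br)c1Br | starting material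
6 | potassium 2,3,4,5-tetrabromo-6-hydroxyphenolate | [K+].[O-]c1c(O)c(Br)c(Br)c(Br)c1Br | intermediate
7 | (2,4-dibromophenyl)(2,3,4,5-tetrabromo-6-hydroxyphenoxy)(2,4,6-trimethoxyphenyl)-λ3-iodane | COc1cc(OC)c(I(Oc2c(O)c(Br)c(Br)c(Br)c2Br)c2ccc(Br)cc2Br)c(OC)c1 | intermediate
8 | 3,4,5,6-tetrabromo-2-(2,4-dibromophenoxy)phenol | Oc1c(Br)c(Br)c(Br)c(Br)c1Oc1ccc(Br)cc1Br | target

**Totals and risks**
Total step count: 2. Longest linear sequence: 2 steps (1 → 4 → 8). The route has only two steps, so both are ranked and there is no third.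

Most likely to fail: step 2. The free catechol may be arylated twice, the hindered and weakly nucleophilic phenoxide may couple slowly, or the catecholate may chelate or reduce the trivalent iodine. The fallback sets out from 6 and comes back at 8 by masking the second oxygen before the aryl transfer. Salt 6 is alkylated with chloromethyl methyl ether (COCCl) in THF at 0 °C to give 2,3,4,5-tetrabromo-6-(methoxymethoxy)phenol F1. F1 is deprotonated with KOtBu to potassium 2,3,4,5-tetrabromo-6-(methoxymethoxy)phenolate F2 (not isolated). F2 reacts with 4 in THF/MeCN at 60 °C through (2,4-dibromophenyl)[2,3,4,5-tetrabromo-6-(methoxymethoxy)phenoxy](2,4,6-trimethoxyphenyl)-λ3-iodane F3 (not isolated) to give 1,2,3,4-tetrabromo-5-(2,4-dibromophenoxy)-6-(methoxymethoxy)benzene F4. HCl in MeOH at 40 °C then cleaves the acetal and gives 8.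

Second: step 1. Oxidation of the electron-poor, ortho-brominated iodide may be slow, trimethoxybenzene may be oxidised by electron transfer instead of attacking iodine, or the unsymmetrical salt may not crystallise. The fallback sets out from 1 and comes back at 8 by using a symmetrical salt with no dummy arene. Iodide 1 is oxidised with mCPBA and TfOH in ClCH2CH2Cl to 2,4-dibromo-1-[hydroxy(trifluoromethanesulfonyloxy)-λ3-iodanyl]benzene F5 (not isolated). F5 is attacked at C4 by bought 1,3-dibromobenzene (Brc1cccc(Br)c1) at 60 °C to give bis(2,4-dibromophenyl)iodonium trifluoromethanesulfonate F6. F6 takes the place of 4 in the reaction with 6 and forms bis(2,4-dibromophenyl)(2,3,4,5-tetrabromo-6-hydroxyphenoxy)-λ3-iodane F7 (not isolated). F7 collapses to 8 and returns one equivalent of 1 for re-use.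

**Further compounds**
F1 | step 2 | 2,3,4,5-tetrabromo-6-(methoxymethoxy)phenol | COCOc1c(O)c(Br)c(Br)c(Br)c1Br
F2 | step 2 | potassium 2,3,4,5-tetrabromo-6-(methoxymethoxy)phenolate | [K+].COCOc1c([O-])c(Br)c(Br)c(Br)c1Br
F3 | step 2 | (2,4-dibromophenyl)[2,3,4,5-tetrabromo-6-(methoxymethoxy)phenoxy](2,4,6-trimethoxyphenyl)-λ3-iodane | COCOc1c(OI(c2ccc(Br)cc2Br)c2c(OC)cc(OC)cc2OC)c(Br)c(Br)c(Br)c1Br
F4 | step 2 | 1,2,3,4-tetrabromo-5-(2,4-dibromophenoxy)-6-(methoxymethoxy)benzene | COCOc1c(Oc2ccc(Br)cc2Br)c(Br)c(Br)c(Br)c1Br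
F5 | step 1 | 2,4-dibromo-1-[hydroxy(trifluoromethanesulfonyloxy)-λ3-iodanyl]benzene | OI(OS(=O)(=O)C(F)(F)F)c1ccc(Br)cc1Br
F6 | step 1 | bis(2,4-dibromophenyl)iodonium trifluoromethanesulfonate | Brc1ccc([I+]c2ccc(Br)cc2Br)c(Br)c1.[O-]S(=O)(=O)C(F)(F)F
F7 | step 1 | bis(2,4-dibromophenyl)(2,3,4,5-tetrabromo-6-hydroxyphenoxy)-λ3-iodane | Oc1c(OI(c2ccc(Br)cc2Br)c2ccc(Br)cc2Br)c(Br)c(Br)c(Br)c1Br
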